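The route rests on the skipped Z,Z-diene C5=C6–C7–C8=C9 of the acyl chain (C1 is the ketone carbon on the phloroglucinol ring). Both alkenes are carried as alkynes, which turns the doubly allylic C7 into a propargylic bromide and C6 into a terminal acetylide carbon. One copper-mediated C(sp)–C(sp3) coupling then joins the MOM-protected 5-hexynoyl phloroglucinol (C1–C6 and the ring) to a C7–C20 enediyne bromide that already carries the 15S benzoate and the 13E and 17Z alkenes. A single Lindlar semi-hydrogenation sets the 5Z, 8Z and 11Z alkenes together, and one deprotection releases the target.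

Key step: step 8

Remark: the acyl chain is numbered C1 (ketone carbon) to C20 (methyl) throughout, and ring A is the phloroglucinol ring; the benzoate introduced in step 3 serves as the C15 protecting group until the last step.

Step 1
Reactants: 1 phloroglucinol (benzene-1,3,5-triol); 2 hex-5-ynenitrile
Product: 4 1-(2,4,6-trihydroxyphenyl)hex-5-yn-1-one, via ketiminium chloride 3 (not isolated)
Conditions: ZnCl2, HCl (g), Et2O, 0 °C; then H2O, reflux
Reagents that add atoms: water, O
Why: Hoesch reaction, in which the nitrile activated by HCl/ZnCl2 acylates the electron-rich ring A once (the precipitating ketiminium salt deactivates the ring), the unactivated terminal alkyne is inert to HCl in ether at 0 °C, and aqueous hydrolysis releases the ketone.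

Step 2
Reactants: 4 1-(2,4,6-trihydroxyphenyl)hex-5-yn-1-one
Product: 5 1-[2,4,6-tris(methoxymethoxy)phenyl]hex-5-yn-1-one
Conditions: NaH (3.1 equiv), MOMCl (3.3 equiv), DMF, 0 °C → rt
Reagents that add atoms: chloromethyl methyl ether (MOMCl), COCCl
Why: Williamson-type O-alkylation of the three phenoxides, including the two hydrogen-bonded ones beside the ketone, so that no phenol can be O-propargylated in step 8; the near-stoichiometric NaH leaves the alkyne C–H and the ketone α-CH2 alone.

Step 3
Reactants: 6 (Z)-hept-4-enal
Product: 7 (2S,4Z)-1-oxohept-4-en-2-yl benzoate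
Conditions: (BzO)2, (S)-2-(triphenylmethyl)pyrrolidine (10 mol%), hydroquinone (10 mol%), THF, 0 °C; NaHCO3 wash, used crude
Reagents that add atoms: dibenzoyl peroxide, O=C(OOC(=O)c1ccccc1)c1ccccc1
Why: enamine-catalysed asymmetric α-benzoyloxylation of an aldehyde, in which the E-enamine of 6 attacks the peroxide O–O bond from the face opposite the trityl group of the (S)-catalyst and so sets C15 as S, while hydroquinone suppresses radical decomposition of the peroxide and the 17Z alkene is left alone.

Step 4
Reactants: 7 (2S,4Z)-1-oxohept-4-en-2-yl benzoate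
Product: 8 (3S,1E,5Z)-1-iodoocta-1,5-dien-3-yl benzoate
Conditions: CrCl2, CHI3, THF, 0 °C → rt
Reagents that add atoms: iodoform, IC(I)I
Why: Takai olefination, in which the geminal dichromium species from CHI3 and CrCl2 adds to the aldehyde and eliminates to the E-vinyl iodide (the 13E alkene) under neutral conditions that should not epimerise the α-acyloxy stereocenter.

Step 5
Reactants: 9 propargyl alcohol (prop-2-yn-1-ol); 10 propargyl bromide (3-bromoprop-1-yne)
Product: 12 hexa-2,5-diyn-1-ol, via bis(bromomagnesium) derivative 11 (not isolated)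
Conditions: EtMgBr (2 equiv), THF, 0 °C → 40 °C; then CuCl (cat.), 10, THF, rt → 50 °C; then H2O
Reagents that add atoms: none
Why: copper-catalysed alkylation of an alkynylmagnesium halide by a propargylic bromide, in which only the carbon–magnesium bond of the dianion displaces bromide (the magnesium alkoxide is inert), giving the skipped diyne with a free terminal alkyne for step 6.

Step 6
Reactants: 8 (3S,1E,5Z)-1-iodoocta-1,5-dien-3-yl benzoate; 12 hexa-2,5-diyn-1-ol
Product: 13 (9S,7E,11Z)-1-hydroxytetradeca-7,11-dien-2,5-diyn-9-yl benzoate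
Conditions: PdCl2(PPh3)2 (cat.), CuI (cat.), Et3N, THF (degassed), 0 °C → rt
Reagents that add atoms: none
Why: Sonogashira coupling, in which zerovalent palladium inserts into the vinyl C–I bond rapidly at 0 °C with retention of the E geometry, and a tertiary amine at low temperature should avoid amination or ionisation of the allylic benzoate and isomerisation of the skipped diyne.

Step 7
Reactants: 13 (9S,7E,11Z)-1-hydroxytetradeca-7,11-dien-2,5-diyn-9-yl benzoate
Product: 14 (9S,7E,11Z)-1-bromotetradeca-7,11-dien-2,5-diyn-9-yl benzoate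
Conditions: CBr4, PPh3, CH2Cl2, −20 → 0 °C; used at once
Reagents that add atoms: carbon tetrabromide, BrC(Br)(Br)Br
Why: Appel reaction, in which bromide displaces the oxyphosphonium of the primary propargylic alcohol under neutral conditions that leave the benzoate, the enediyne and C15 untouched.

Step 8
Reactants: 5 1-[2,4,6-tris(methoxymethoxy)phenyl]hex-5-yn-1-one; 14 (9S,7E,11Z)-1-bromotetradeca-7,11-dien-2,5-diyn-9-yl benzoate
Product: 15 (13E,15S,17Z)-15-(benzoyloxy)-1-[2,4,6-tris(methoxymethoxy)phenyl]icosa-13,17-dien-5,8,11-triyn-1-one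
Conditions: CuI (0.5 equiv), K2CO3 (1.5 equiv), DMF, rt, argon
Reagents that add atoms: none
Why: K2CO3 and CuI convert the terminal alkyne C6–H of 5 into an alkynylcopper species (monovalent copper), which displaces bromide from the propargylic carbon C7 of 14 (oxidative addition to a transient trivalent copper species and reductive elimination, overall SN2), forming the C6–C7 bond and the 5,8,11-triyne. The closest known reaction type is the copper-mediated coupling of 1-alkynes with propargylic halides to give skipped diynes. No ring is closed and no stereocenter is formed; C15 is remote and untouched, and its benzoate survives the weak, non-nucleophilic carbonate base. The selectivity needed is attack at the α carbon C7 and not at the γ carbon C9 (SN2′, which would give an allene), together with no base-induced isomerisation of the skipped diynes; the unhindered primary bromide, the soft copper nucleophile and carbonate at room temperature should secure both. O-Propargylation of ring A is excluded because all three phenols are MOM ethers, and the aryl ketone is not enolised by K2CO3.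

Step 9
Reactants: 15 (13E,15S,17Z)-15-(benzoyloxy)-1-[2,4,6-tris(methoxymethoxy)phenyl]icosa-13,17-dien-5,8,11-triyn-1-one
Product: 16 (5Z,8Z,11Z,13E,15S,17Z)-15-(benzoyloxy)-1-[2,4,6-tris(methoxymethoxy)phenyl]icosa-5,8,11,13,17-pentaen-1-one
Conditions: H2 (1 atm), Pd/CaCO3 poisoned with Pb(OAc)2 (Lindlar catalyst), quinoline, EtOAc/hexane, 0 °C → rt, stopped after uptake of three equivalents
Reagents that add atoms: none
Why: Lindlar semi-hydrogenation, in which syn delivery of hydrogen on the poisoned palladium surface turns each of the three alkynes into a Z-alkene, quinoline holds back over-reduction and isomerisation, and the 13E and 17Z alkenes, ketone, acetals and benzoate are not touched.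

Step 10
Reactants: 16 (5Z,8Z,11Z,13E,15S,17Z)-15-(benzoyloxy)-1-[2,4,6-tris(methoxymethoxy)phenyl]icosa-5,8,11,13,17-pentaen-1-one
Product: 18 (5Z,8Z,11Z,13E,15S,17Z)-15-hydroxy-1-(2,4,6-trihydroxyphenyl)icosa-5,8,11,13,17-pentaen-1-one, via tris(trimethylsilyl) ether 17 (not isolated)
Conditions: TMSOTf (6 equiv), 2,2'-bipyridyl (9 equiv), CH2Cl2, 0 °C → rt; then MeOH, K2CO3, rt, argon; citric acid buffer work-up
Reagents that add atoms: none
Why: silyl triflate/2,2'-bipyridyl cleavage of aryl MOM ethers converts the three acetals into aryl silyl ethers without protic acid, so the ionisable dienyl C15–O bond is spared, and base-catalysed methanolysis (Zemplén-type transesterification) then cleaves the aryl O–Si bonds and removes the benzoate by acyl–oxygen cleavage, which leaves C15 as S.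

Compound list
1 | phloroglucinol (benzene-1,3,5-triol) | Oc1cc(O)cc(O)c1 | starting material
2 | hex-5-ynenitrile | C#CCCCC#N | starting material
3 | 1-(2,4,6-trihydroxyphenyl)hex-5-yn-1-iminium chloride (ketiminium chloride, not isolated) | C#CCCCC(=[NH2+])c1c(O)cc(O)cc1O.[Cl-] | intermediate
4 | 1-(2,4,6-trihydroxyphenyl)hex-5-yn-1-one | C#CCCCC(=O)c1c(O)cc(O)cc1O | intermediate
5 | 1-[2,4,6-tris(methoxymethoxy)phenyl]hex-5-yn-1-one | C#CCCCC(=O)c1c(OCOC)cc(OCOC)cc1OCOC | intermediate
6 | (Z)-hept-4-enal | CC/C=C\CCC=O | starting material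
7 | (2S,4Z)-1-oxohept-4-en-2-yl benzoate | CC/C=C\C[C@H](OC(=O)c1ccccc1)C=O | intermediate
8 | (3S,1E,5Z)-1-iodoocta-1,5-dien-3-yl benzoate | CC/C=C\C[C@H](OC(=O)c1ccccc1)/C=C/I | intermediate
9 | propargyl alcohol (prop-2-yn-1-ol) | C#CCO | starting material
10 | propargyl bromide (3-bromoprop-1-yne) | C#CCBr | starting material
11 | bis(bromomagnesium) derivative of propargyl alcohol (C- and O-magnesiated, not isolated) | Br[Mg]OCC#C[Mg]Br | intermediate
12 | hexa-2,5-diyn-1-ol | C#CCC#CCO | intermediate
13 | (9S,7E,11Z)-1-hydroxytetradeca-7,11-dien-2,5-diyn-9-yl benzoate | CC/C=C\C[C@H](OC(=O)c1ccccc1)/C=C/C#CCC#CCO | intermediate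
14 | (9S,7E,11Z)-1-bromotetradeca-7,11-dien-2,5-diyn-9-yl benzoate | CC/C=C\C[C@H](OC(=O)c1ccccc1)/C=C/C#CCC#CCBr | intermediate
15 | (13E,15S,17Z)-15-(benzoyloxy)-1-[2,4,6-tris(methoxymethoxy)phenyl]icosa-13,17-dien-5,8,11-triyn-1-one | CC/C=C\C[C@H](OC(=O)c1ccccc1)/C=C/C#CCC#CCC#CCCCC(=O)c1c(OCOC)cc(OCOC)cc1OCOC | intermediate
16 | (5Z,8Z,11Z,13E,15S,17Z)-15-(benzoyloxy)-1-[2,4,6-tris(methoxymethoxy)phenyl]icosa-5,8,11,13,17-pentaen-1-one | CC/C=C\C[C@H](OC(=O)c1ccccc1)/C=C/C=C\C/C=C\C/C=C\CCCC(=O)c1c(OCOC)cc(OCOC)cc1OCOC | intermediate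
17 | (5Z,8Z,11Z,13E,15S,17Z)-15-(benzoyloxy)-1-[2,4,6-tris(trimethylsilyloxy)phenyl]icosa-5,8,11,13,17-pentaen-1-one (not isolated) | CC/C=C\C[C@H](OC(=O)c1ccccc1)/C=C/C=C\C/C=C\C/C=C\CCCC(=O)c1c(O[Si](C)(C)C)cc(O[Si](C)(C)C)cc1O[Si](C)(C)C | intermediate
18 | (5Z,8Z,11Z,13E,15S,17Z)-15-hydroxy-1-(2,4,6-trihydroxyphenyl)icosa-5,8,11,13,17-pentaen-1-one | CC/C=C\C[C@H](O)/C=C/C=C\C/C=C\C/C=C\CCCC(=O)c1c(O)cc(O)cc1O | target

Total step count: 10 steps.
Longest linear sequence: 7 steps (steps 3, 4, 6, 7, 8, 9 and 10, from (Z)-hept-4-enal 6).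

Steps most likely to fail

Step 9. The semi-hydrogenation may over-reduce the pentaene, stop short at the conjugated C11≡C12 alkyne, or isomerise the new Z,E-diene on the palladium surface. The fallback splits the reduction by mechanism and sets out from 15. Zn dust activated with Cu(OAc)2 and AgNO3 in MeOH/H2O reduces by electron transfer and cis protonation only the alkyne that is conjugated to the 13E alkene. This should give (11Z,13E,15S,17Z)-15-(benzoyloxy)-1-[2,4,6-tris(methoxymethoxy)phenyl]icosa-11,13,17-trien-5,8-diyn-1-one F1. The remaining isolated skipped diyne is then semi-hydrogenated with P-2 nickel (Ni(OAc)2, NaBH4, ethylenediamine, H2, EtOH), which does not isomerise conjugated dienes, and the route is rejoined at 16.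

Step 10. The silyl triflate may ionise the dienyl C15–O bond (allylic transposition or elimination), or the two acetals beside the ketone may cleave incompletely in the one-pot sequence. The fallback separates the two deprotections, changes the mechanism of acetal cleavage, and sets out from 16. K2CO3 in MeOH first removes only the benzoate and should give (5Z,8Z,11Z,13E,15S,17Z)-15-hydroxy-1-[2,4,6-tris(methoxymethoxy)phenyl]icosa-5,8,11,13,17-pentaen-1-one F2. The three aryl MOM groups are then removed by thiol-assisted Lewis-acid cleavage (ZnBr2, n-PrSH, CH2Cl2, 0 °C, short contact), in which the soft thiol traps each methoxymethyl unit as a thioacetal. This arrives directly at target 18.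

Step 6. Zerovalent palladium may ionise the allylic benzoate, with loss of configuration at C15 or 1,3-transposition, and the amine may isomerise the skipped diyne. The fallback builds 13 without palladium and sets out from aldehyde 7. A Horner–Wadsworth–Emmons reaction with the lithium salt of diethyl [3-(trimethylsilyl)prop-2-yn-1-yl]phosphonate (CCOP(=O)(CC#C[Si](C)(C)C)OCC; LiHMDS, THF, −78 °C) should give the E-enyne (3E,5S,7Z)-1-(trimethylsilyl)deca-3,7-dien-1-yn-5-yl benzoate F3. Desilylation (TBAF, AcOH, THF, 0 °C) should give (3E,5S,7Z)-deca-3,7-dien-1-yn-5-yl benzoate F4. Copper-mediated coupling of F4 with 4-chlorobut-2-yn-1-ol (OCC#CCCl; CuI, K2CO3, DMF, as in step 8) then adds C7–C10 and returns to 13.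

Further compounds
F1 | step 9 | (11Z,13E,15S,17Z)-15-(benzoyloxy)-1-[2,4,6-tris(methoxymethoxy)phenyl]icosa-11,13,17-trien-5,8-diyn-1-one | CC/C=C\C[C@H](OC(=O)c1ccccc1)/C=C/C=C\CC#CCC#CCCCC(=O)c1c(OCOC)cc(OCOC)cc1OCOC
F2 | step 10 | (5Z,8Z,11Z,13E,15S,17Z)-15-hydroxy-1-[2,4,6-tris(methoxymethoxy)phenyl]icosa-5,8,11,13,17-pentaen-1-one | CC/C=C\C[C@H](O)/C=C/C=C\C/C=C\C/C=C\CCCC(=O)c1c(OCOC)cc(OCOC)cc1OCOC
F3 | step 6 | (3E,5S,7Z)-1-(trimethylsilyl)deca-3,7-dien-1-yn-5-yl benzoate | CC/C=C\C[C@H](OC(=O)c1ccccc1)/C=C/C#C[Si](C)(C)C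
F4 | step 6 | (3E,5S,7Z)-deca-3,7-dien-1-yn-5-yl benzoate | CC/C=C\C[C@H](OC(=O)c1ccccc1)/C=C/C#C
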